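- Raise the temperature of these flasks and two times shorten: τs, in which the substrate falls by a factor e while the free catalyst stands at its charge, and τc, the life of the free catalyst itself.

| flask | substrate | reagent | free catalyst | temperature | remark | time |
|---|---|---|---|---|---|---|
| north | 0.056 M | 1.5 equiv | 0.25 mol% | 5 °C | run made earlier |  |
| south | 0.056 M | 1.5 equiv | 0.38 mol% | 40 °C | run made earlier |  |
| autumn | 0.056 M | 1.50 equiv | 0.5 mol% | 10 °C |  | 15 min |
| midnight | 0.056 M | 1.50 equiv | 0.5 mol% | 40 °C |  | 15 min |
| spring | 0.056 M | 1.50 equiv | 0.5 mol% | 70 °C |  | 15 min |

| run | time / min | product / % | substrate / % |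
|---|---|---|---|
| north | 5.00 | 14.8 | 86.5 |
| north | 10.0 | 24.3 | 75.0 |
| north | 15.0 | 36.1 | 64.7 |
| north | 20.0 | 43.9 | 55.8 |
| south | 1.00 | 20.5 | 78.5 |
| south | 2.50 | 41.9 | 58.1 |
| south | 3.00 | 46.6 | 54.5 |
| south | 5.00 | 60.7 | 39.4 |

(scatter of a reading: 0.5 percentage points)

- the earlier runs were read with a standard deviation of 0.5 percentage points

1. the best flask by amount of product, in percent of the substrate charged; "all alike" if 1.5 percentage points covers them all (autumn / midnight / spring / all alike)
2. amount of product at the end, in percent of the substrate charged, autumn
3. amount of product at the end, in percent of the substrate charged, midnight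
4. amount of product at the end, in percent of the substrate charged, spring

- Take the first-order decay that the north readings show and a catalyst that dies exponentially. With S the fraction of substrate left, L = −ln S then follows L(t) = (τc/τs)(1 − e^(−t/τc)), so L at a doubled time over L at t, less one, equals e^(−t/τc).
- In south this test between 2.50 min and 5.00 min reads 0.715, so τc is 7.46 min. The same readings give Λ = τc/τs of 1.91, the catalyst's budget, the total L that a charge of free catalyst can pay for before it is spent, and so τs is 3.91 min.
- In north the test between 10.0 min and 20.0 min reads 1.03, above the value of one that the formula allows, so this reading carries scatter and the test sees no loss of catalyst in north without showing that there is none. You take it as your own assumption that τc shortens more steeply with heat than τs, so that Λ shrinks as a flask warms.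
- Your own reckoning lets loading shorten τs and leave τc alone. Midnight then has Λ = 2.51 and reaches 88.6% product. Autumn, from north's rate at its doubled loading, passes 58.3% before any warming, and spring should fall below midnight.
- The forecast names midnight, with 67.5% (64% to 70%) for autumn, 88% (82% to 92%) for midnight and 27% (12% to 50%) for spring, “so the catalyst dies quickly”.
- The flasks give 70.9% in autumn, 95.6% in midnight and 55.1% in spring, and the best is midnight.

    substrate + reagent + free catalyst → product + free catalyst, rate k1*[substrate]*[reagent]*[free catalyst]/(1 + ([substrate]/sat1)) (7.60 mM, k = 1.20 × 10⁵ L² mol⁻² min⁻¹, Ea = 36.0 kJ mol⁻¹)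
    reagent + free catalyst → spent catalyst (k = 2.70 L mol⁻¹ min⁻¹, Ea = 64.0 kJ mol⁻¹)
    (constants at 40 °C)

- Read the budget where the catalyst has finished. In midnight, with free catalyst at 0% after 150 min, L stands at 5.12, twice what south promised. In spring, free catalyst is down to 0.00658% after 7.50 min, substrate stays at 44.9%, and L stands at 0.801. The death of the catalyst has an activation energy 28.0 kJ mol⁻¹ above that of the conversion.

The runs are simulated from invented constants; the scatter is artificial.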